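The oxolane is disconnected at O1–C5 and C2–C3. O1–C2 with its aryl group is the carbonyl of 3,4,5-trimethoxybenzaldehyde; C3–C4–C5, whose central carbon C4 carries a one-carbon branch, is an ester-bearing trimethylenemethane. A single palladium-catalysed [3+2] cycloaddition of the silylmethyl allylic acetate 4 to the aldehyde closes the ring, forms both bonds, sets C2 (chiral ligand) and C3 (trans to aryl), and leaves C4 as an exocyclic methylene. That alkene then takes the second trimethoxybenzyl group by hydroboration anti to the C3 arm and B-alkyl Suzuki coupling. The precursor is methyl 4-acetoxy-3-[(trimethylsilyl)methyl]but-2-enoate, made in two steps from an ynoate.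

Key step: step 3

Assumption: the phosphoramidite antipode that directs addition to the Si face of 5 (giving 2S) is identified in a first run, both antipodes being accessible; the oxolane keeps the locants O1, C2 (aryl), C3 (CH2O arm), C4, C5 in all names.

Step 1
Reactants: 1 methyl 4-hydroxybut-2-ynoate
Product: 2 methyl 4-acetoxybut-2-ynoate
Conditions: Ac2O (1.5 equiv), Sc(OTf)3 (1 mol %), MeCN, 0 °C
Reagents that add atoms: acetic anhydride, CC(=O)OC(C)=O
Why: Lewis-acid-catalysed O-acylation of the primary propargylic alcohol with the anhydride runs without amine base, which avoids the base-triggered isomerisation and conjugate additions to which hydroxy ynoates are prone.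

Step 2
Reactants: 2 methyl 4-acetoxybut-2-ynoate; 3 (trimethylsilyl)methylmagnesium chloride
Product: 4 methyl (E)-4-acetoxy-3-[(trimethylsilyl)methyl]but-2-enoate
Conditions: 3 (2.2 equiv), CuBr·SMe2 (1.1 equiv), THF, −40 °C; then 2, −78 °C; MeOH, then aq. NH4Cl at −78 °C
Reagents that add atoms: none
Why: Michael-type syn-carbocupration of the ynoate by the silylmethyl cuprate puts CH2SiMe3 on C3, and protonation of the alkenylcopper with retention should give the E enoate (ester trans to CH2SiMe3); at −78 °C conjugate addition should outrun SN2′ displacement of the propargylic acetate, and the alkene geometry is erased in step 3 in any case.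

Step 3
Reactants: 4 methyl (E)-4-acetoxy-3-[(trimethylsilyl)methyl]but-2-enoate (1.5 equiv); 5 3,4,5-trimethoxybenzaldehyde
Product: 6 methyl (2S,3S)-4-methylidene-2-(3,4,5-trimethoxyphenyl)oxolane-3-carboxylate (2,3-trans)
Conditions: Pd(dba)2 (5 mol %), BINOL-derived phosphoramidite of trans-2,5-bis(2-naphthyl)pyrrolidine (antipode giving 2S, 10 mol %), In(acac)3 (10 mol %), toluene, rt to 50 °C
Reagents that add atoms: none
Why: Zerovalent palladium, formed from Pd(dba)2 and the phosphoramidite, ionises the allylic acetate of 4, and the acetate released removes the silyl group as Me3SiOAc to give the zwitterionic trimethylenemethane–palladium complex, in which the negative charge settles on the ester-bearing carbon whatever the geometry of 4. That carbon adds to the carbonyl carbon of 5, which In(acac)3 activates (C2–C3), and the resulting alkoxide closes the oxolane by intramolecular O-allylation at the unsubstituted CH2 terminus of the π-allylpalladium (O1–C5; a five-membered closure, 5-exo-tet when the allyl is drawn σ-bound at C5), which returns zerovalent palladium and leaves the exocyclic methylene at C4. The closest known reaction type is the palladium-catalysed trimethylenemethane [3+2] cycloaddition of 2-(silylmethyl)allyl acetates to aryl aldehydes under indium co-catalysis, combined with the known behaviour of acceptor-substituted (cyano) donors, which react through their substituted carbon. C2 is set by the chiral ligand on palladium, which must select the Si face of the aldehyde; C3 follows from C2, because the ester takes the position trans to the aryl group in the ring-forming event and the acidic C3–H allows equilibration to the trans isomer. The step needs C–C bond formation through the substituted terminus, which ester stabilisation of the anion secures, and it needs the alkene to stay exocyclic, which is why the medium is kept near neutral and 6 is reduced at once.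

Step 4
Reactants: 6 methyl (2S,3S)-4-methylidene-2-(3,4,5-trimethoxyphenyl)oxolane-3-carboxylate
Product: 7 [(2S,3R)-4-methylidene-2-(3,4,5-trimethoxyphenyl)oxolan-3-yl]methanol
Conditions: i-Bu2AlH (2.5 equiv), CH2Cl2, −78 °C; aq. potassium sodium tartrate
Reagents that add atoms: none
Why: Hydride reduction of the ester to the primary alcohol with i-Bu2AlH at −78 °C is non-basic, so the acidic allylic C3–H should neither epimerise nor let the alkene move into conjugation; no stereocenter is touched (the C3 descriptor changes only through the priority rules).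

Step 5
Reactants: 7 [(2S,3R)-4-methylidene-2-(3,4,5-trimethoxyphenyl)oxolan-3-yl]methanol
Product: 8 tert-butyldimethyl{[(2S,3R)-4-methylidene-2-(3,4,5-trimethoxyphenyl)oxolan-3-yl]methoxy}silane
Conditions: TBSCl (1.2 equiv), imidazole (2.5 equiv), DMF, 0 °C to rt
Reagents that add atoms: tert-butyldimethylsilyl chloride, CC(C)(C)[Si](C)(C)Cl
Why: Imidazole-promoted silylation of a primary alcohol is routine; the bulky silyl ether enlarges the C3 arm for face control in step 6 and keeps the hydroxyl from consuming borane.

Step 6
Reactants: 8 tert-butyldimethyl{[(2S,3R)-4-methylidene-2-(3,4,5-trimethoxyphenyl)oxolan-3-yl]methoxy}silane; 9 5-bromo-1,2,3-trimethoxybenzene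
Product: 11 tert-butyldimethyl{[(2S,3R,4R)-2-(3,4,5-trimethoxyphenyl)-4-[(3,4,5-trimethoxyphenyl)methyl]oxolan-3-yl]methoxy}silane, via B-alkyl-9-borabicyclononane 10 (not isolated)
Conditions: 9-BBN (1.5 equiv), THF, 0 °C to rt; then 9 (1.2 equiv), Pd(dppf)Cl2 (5 mol %), aq. K3PO4 (3 equiv), DMF, 60 °C
Reagents that add atoms: none
Why: Hydroboration with 9-BBN puts boron on the terminal carbon and delivers hydrogen to C4 from the face opposite the adjacent CH2OTBS arm, which sets 4R with the new CH2 cis to that arm, and the B-alkyl Suzuki–Miyaura coupling of the primary alkylborane with the aryl bromide then forms the benzylic C–C bond without touching a stereocenter.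

Step 7
Reactants: 11 tert-butyldimethyl{[(2S,3R,4R)-2-(3,4,5-trimethoxyphenyl)-4-[(3,4,5-trimethoxyphenyl)methyl]oxolan-3-yl]methoxy}silane
Product: 12 [(2S,3R,4R)-2-(3,4,5-trimethoxyphenyl)-4-[(3,4,5-trimethoxyphenyl)methyl]oxolan-3-yl]methanol
Conditions: Bu4NF (1.2 equiv), THF, 0 °C to rt
Reagents that add atoms: none
Why: Fluoride-mediated desilylation of a primary silyl ether is mild and involves no stereocenter, so the 2,3-trans-3,4-cis array should be delivered unchanged.

Compound list
1 | methyl 4-hydroxybut-2-ynoate | COC(=O)C#CCO | starting material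
2 | methyl 4-acetoxybut-2-ynoate | COC(=O)C#CCOC(C)=O | intermediate
3 | (trimethylsilyl)methylmagnesium chloride | C[Si](C)(C)C[Mg]Cl | starting material
4 | methyl (E)-4-acetoxy-3-[(trimethylsilyl)methyl]but-2-enoate | COC(=O)/C=C(/C[Si](C)(C)C)COC(C)=O | intermediate
5 | 3,4,5-trimethoxybenzaldehyde | COc1cc(C=O)cc(OC)c1OC | starting material
6 | methyl (2S,3S)-4-methylidene-2-(3,4,5-trimethoxyphenyl)oxolane-3-carboxylate | C=C1CO[C@H](c2cc(OC)c(OC)c(OC)c2)[C@H]1C(=O)OC | intermediate
7 | [(2S,3R)-4-methylidene-2-(3,4,5-trimethoxyphenyl)oxolan-3-yl]methanol | C=C1CO[C@H](c2cc(OC)c(OC)c(OC)c2)[C@H]1CO | intermediate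
8 | tert-butyldimethyl{[(2S,3R)-4-methylidene-2-(3,4,5-trimethoxyphenyl)oxolan-3-yl]methoxy}silane | C=C1CO[C@H](c2cc(OC)c(OC)c(OC)c2)[C@H]1CO[Si](C)(C)C(C)(C)C | intermediate
9 | 5-bromo-1,2,3-trimethoxybenzene | COc1cc(Br)cc(OC)c1OC | starting material
10 | tert-butyl({(2S,3R,4R)-4-[(9-borabicyclo[3.3.1]nonan-9-yl)methyl]-2-(3,4,5-trimethoxyphenyl)oxolan-3-yl}methoxy)dimethylsilane | C1CC2CCCC(C1)B2C[C@H]1CO[C@H](c2cc(OC)c(OC)c(OC)c2)[C@H]1CO[Si](C)(C)C(C)(C)C | intermediate
11 | tert-butyldimethyl{[(2S,3R,4R)-2-(3,4,5-trimethoxyphenyl)-4-[(3,4,5-trimethoxyphenyl)methyl]oxolan-3-yl]methoxy}silane | COc1cc(C[C@H]2CO[C@H](c3cc(OC)c(OC)c(OC)c3)[C@H]2CO[Si](C)(C)C(C)(C)C)cc(OC)c1OC | intermediate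
12 | [(2S,3R,4R)-2-(3,4,5-trimethoxyphenyl)-4-[(3,4,5-trimethoxyphenyl)methyl]oxolan-3-yl]methanol | COc1cc(C[C@H]2CO[C@H](c3cc(OC)c(OC)c(OC)c3)[C@H]2CO)cc(OC)c1OC | target

Total step count: 7. Longest linear sequence: 7 steps (1 → 2 → 4 → 6 → 7 → 8 → 11 → 12).

Steps most likely to fail

1. Step 3. Three processes could defeat it. The ester-stabilised zwitterion may add too slowly or reversibly to the electron-rich aldehyde, so that the donor is lost to protodesilylation or self-reaction. The exocyclic alkene may migrate into conjugation with the ester, which erases C3. The ligand may discriminate the aldehyde faces poorly. The fallback uses known chemistry, sets out from 5 and returns at 7. Aldehyde 5 is vinylated on its Si face with divinylzinc F1 (from vinylmagnesium bromide and ZnCl2) under catalysis by a chiral β-amino alcohol, to give (S)-1-(3,4,5-trimethoxyphenyl)prop-2-en-1-ol F2. Williamson etherification (NaH, propargyl bromide, THF) gives 1,2,3-trimethoxy-5-[(1S)-1-(prop-2-yn-1-yloxy)prop-2-en-1-yl]benzene F3. Epoxidation of the vinyl group (mCPBA, NaHCO3, CH2Cl2) gives 2-[(R)-(prop-2-yn-1-yloxy)(3,4,5-trimethoxyphenyl)methyl]oxirane F4 as a mixture of epimers at the oxirane carbon. The mixture is of no consequence, because trivalent titanium (Cp2TiCl from Cp2TiCl2 and Zn, THF) opens the oxirane to the secondary radical at C3. This radical cyclises 5-exo-dig onto the alkyne and should place the CH2O arm trans to the aryl group; hydrogen abstraction and protic work-up give 7, and the route continues with step 5.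

2. Step 6. The borane may discriminate the two faces of the alkene incompletely, since the C2 aryl group lies on the face it must use. The β-branched alkylborane may also transmetalate slowly with the electron-rich bromide and be lost to protodeboronation. The fallback sets out from 10 and returns at 11, and it reverses the roles of the coupling partners. Oxidation of 10 (NaOH, H2O2) gives [(2S,3R,4S)-3-({[tert-butyl(dimethyl)silyl]oxy}methyl)-2-(3,4,5-trimethoxyphenyl)oxolan-4-yl]methanol F5, at which stage a C4 epimer can be removed by chromatography. Iodination (I2, PPh3, imidazole) gives tert-butyl{[(2S,3R,4R)-4-(iodomethyl)-2-(3,4,5-trimethoxyphenyl)oxolan-3-yl]methoxy}dimethylsilane F6. Zinc insertion (Zn, LiCl, THF) gives {[(2S,3R,4R)-3-({[tert-butyl(dimethyl)silyl]oxy}methyl)-2-(3,4,5-trimethoxyphenyl)oxolan-4-yl]methyl}zinc iodide F7, and Negishi coupling with 9 (Pd(OAc)2, SPhos, THF) should give 11.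

3. Step 2. The silylmethyl group may transfer sluggishly from copper, or the propargylic acetate may be displaced in an SN2′ sense to give an allene. The fallback sets out from 1 and returns at 6. Hydroiodination of 1 (NaI, AcOH, 70 °C; anti addition) gives methyl (Z)-4-hydroxy-3-iodobut-2-enoate F8, whose hydroxymethyl group is trans to the ester and so cannot lactonise. Negishi coupling with (trimethylsilyl)methylzinc chloride F9 (from 3 and ZnCl2; Pd(PPh3)4, THF, rt) gives methyl (Z)-4-hydroxy-3-[(trimethylsilyl)methyl]but-2-enoate F10, an allylic alcohol that is inert to zerovalent palladium. Acetylation (Ac2O, Sc(OTf)3, MeCN) gives methyl (Z)-4-acetoxy-3-[(trimethylsilyl)methyl]but-2-enoate F11. This geometric isomer of 4 gives the same trimethylenemethane complex under the conditions of step 3 and should lead to 6.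

Further compounds
F1 | step 3 | divinylzinc | C=C[Zn]C=C
F2 | step 3 | (S)-1-(3,4,5-trimethoxyphenyl)prop-2-en-1-ol | C=C[C@H](O)c1cc(OC)c(OC)c(OC)c1
F3 | step 3 | 1,2,3-trimethoxy-5-[(1S)-1-(prop-2-yn-1-yloxy)prop-2-en-1-yl]benzene | C#CCO[C@H](c1cc(OC)c(OC)c(OC)c1)C=C
F4 | step 3 | 2-[(R)-(prop-2-yn-1-yloxy)(3,4,5-trimethoxyphenyl)methyl]oxirane (both epimers at the oxirane carbon) | C#CCO[C@H](c1cc(OC)c(OC)c(OC)c1)C1CO1
F5 | step 6 | [(2S,3R,4S)-3-({[tert-butyl(dimethyl)silyl]oxy}methyl)-2-(3,4,5-trimethoxyphenyl)oxolan-4-yl]methanol | OC[C@H]1CO[C@H](c2cc(OC)c(OC)c(OC)c2)[C@H]1CO[Si](C)(C)C(C)(C)C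
F6 | step 6 | tert-butyl{[(2S,3R,4R)-4-(iodomethyl)-2-(3,4,5-trimethoxyphenyl)oxolan-3-yl]methoxy}dimethylsilane | IC[C@H]1CO[C@H](c2cc(OC)c(OC)c(OC)c2)[C@H]1CO[Si](C)(C)C(C)(C)C
F7 | step 6 | {[(2S,3R,4R)-3-({[tert-butyl(dimethyl)silyl]oxy}methyl)-2-(3,4,5-trimethoxyphenyl)oxolan-4-yl]methyl}zinc iodide | I[Zn]C[C@H]1CO[C@H](c2cc(OC)c(OC)c(OC)c2)[C@H]1CO[Si](C)(C)C(C)(C)C
F8 | step 2 | methyl (Z)-4-hydroxy-3-iodobut-2-enoate | COC(=O)/C=C(\I)CO
F9 | step 2 | (trimethylsilyl)methylzinc chloride | C[Si](C)(C)C[Zn]Cl
F10 | step 2 | methyl (Z)-4-hydroxy-3-[(trimethylsilyl)methyl]but-2-enoate | COC(=O)/C=C(\C[Si](C)(C)C)CO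
F11 | step 2 | methyl (Z)-4-acetoxy-3-[(trimethylsilyl)methyl]but-2-enoate | COC(=O)/C=C(\C[Si](C)(C)C)COC(C)=O
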